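**Strategy**

The synthesis rests on cutting ring B of the naphthazarin at C3–C4, C1–C2 and C1–C8a. A single Dötz benzannulation joins the carbene carbon of an aryl(methoxy)carbene complex of Cr(CO)5 (C4), one CO ligand (C1) and the two carbons of a terminal alkyne (C2, C3), so that ring B appears with oxygen on C1 and C4, hydrogen on C3 and the complete side chain on C2, the C1' stereocentre and its senecioate ester being carried in unchanged. The precursors are the 2,5-dimethoxyphenyl carbene complex and an enantiopure propargylic ester made by asymmetric transfer hydrogenation; two oxidative operations then convert the trimethoxynaphthol into the target.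

Key step: step 7

Remarks on the chemistry:
- The target is one tautomer of a 5,8-dihydroxy-1,4-naphthoquinone. The tautomers interconvert rapidly, so it does not matter which ring ends as the quinone.
- Numbering follows the naphthalene core (side chain on C2, carbinol carbon C1').
- The η6-bound Cr(CO)3 fragment of 16 is written in SMILES as a dot-separated component.

**Route**

Step 1
Reactants: 1 2-bromo-1,4-dimethoxybenzene; 2 hexacarbonylchromium, Cr(CO)6
Product: 5 pentacarbonyl[(2,5-dimethoxyphenyl)(methoxy)methylidene]chromium, via 2,5-dimethoxyphenyllithium 3 (not isolated), via lithium acylchromate 4 (not isolated)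
Conditions: n-BuLi, THF, −78 °C; Cr(CO)6, −78 °C → rt; solvent exchange; Me3OBF4, CH2Cl2, 0 °C → rt
Reagents that add atoms: trimethyloxonium tetrafluoroborate, C[O+](C)C.F[B-](F)(F)F
Why: Fischer carbene synthesis, in which bromine–lithium exchange gives the aryllithium, this adds to a CO ligand of Cr(CO)6, and the hard oxonium salt methylates the acylchromate on oxygen.

Step 2
Reactants: 6 4-methylpent-3-enoic acid
Product: 8 N-methoxy-N,4-dimethylpent-3-enamide, via acyl imidazolide 7 (not isolated)
Conditions: CDI, CH2Cl2, 0 °C → rt; then MeNH(OMe)·HCl, rt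
Reagents that add atoms: N,O-dimethylhydroxylamine hydrochloride, CNOC.Cl
Why: Amide coupling through the acyl imidazolide needs no strong base, so the β,γ-double bond should stay out of conjugation.

Step 3
Reactants: 8 N-methoxy-N,4-dimethylpent-3-enamide; 9 ethynyltrimethylsilane
Product: 11 6-methyl-1-(trimethylsilyl)hept-5-en-1-yn-3-one, via lithium (trimethylsilyl)acetylide 10 (not isolated)
Conditions: n-BuLi, THF, −78 °C; then 8, −78 → −20 °C; cold sat. aq. NH4Cl quench
Reagents that add atoms: none
Why: Weinreb ketone synthesis, in which the acetylide adds only once because the N-methoxy-N-methyl amide holds the adduct until the cold quench, which also protects the skipped enone from isomerisation and from amine addition.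

Step 4
Reactants: 11 6-methyl-1-(trimethylsilyl)hept-5-en-1-yn-3-one
Product: 12 (3R)-6-methyl-1-(trimethylsilyl)hept-5-en-1-yn-3-ol
Conditions: Ru[(1R,2R)-TsNCH(Ph)CH(Ph)NH](η6-p-cymene) (cat.), i-PrOH, rt
Reagents that add atoms: none
Why: Noyori asymmetric transfer hydrogenation of an alkynyl ketone, in which the base-free 16-electron amido complex of divalent ruthenium with the (R,R)-diamine delivers hydride to the face that gives the (R)-propargylic alcohol (the alkynyl group takes the role of the aryl group of an aryl ketone), so the catalyst sets C3.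

Step 5
Reactants: 12 (3R)-6-methyl-1-(trimethylsilyl)hept-5-en-1-yn-3-ol
Product: 13 (3R)-6-methylhept-5-en-1-yn-3-ol
Conditions: K2CO3 (cat.), MeOH, 0 °C → rt; careful concentration (volatile)
Reagents that add atoms: none
Why: Base-catalysed methanolysis of the C(sp)–Si bond (protodesilylation) should free the terminal alkyne without touching the carbinol centre.

Step 6
Reactants: 13 (3R)-6-methylhept-5-en-1-yn-3-ol; 14 3-methylbut-2-enoic acid
Product: 15 (3R)-6-methylhept-5-en-1-yn-3-yl 3-methylbut-2-enoate
Conditions: DCC, DMAP (cat.), CH2Cl2, 0 °C → rt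
Reagents that add atoms: none
Why: Steglich esterification activates the acid and not the alcohol, so the C–O bond at the stereocentre is never broken, and it avoids the vinylketene pathway by which the acid chloride with an amine base would move the enoate double bond out of conjugation.

Step 7
Reactants: 5 pentacarbonyl[(2,5-dimethoxyphenyl)(methoxy)methylidene]chromium (slight excess); 15 (3R)-6-methylhept-5-en-1-yn-3-yl 3-methylbut-2-enoate
Product: 17 (1R)-1-(1-hydroxy-4,5,8-trimethoxynaphthalen-2-yl)-4-methylpent-3-en-1-yl 3-methylbut-2-enoate, via Cr(CO)3 naphthol complex 16 (not isolated)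
Conditions: THF, 45–50 °C, Ar; then Et2O, air, hν, rt
Reagents that add atoms: none
Why: Dötz benzannulation: thermal loss of one CO from 5 opens a site at which the alkyne binds and inserts into the Cr=C bond, its CH terminus bonding to the carbene carbon (C3–C4), and CO insertion then gives a chromium-bound vinylketene whose ketene carbon is attached to the substituted alkyne carbon (C1–C2). Ring B closes by 6π-electrocyclisation of this aryl-vinylketene onto the one unsubstituted ortho carbon of the aryl group (C1–C8a), and tautomerisation gives the naphthol as its Cr(CO)3 complex 16, which air and light demetalate. The closest known reaction type is the benzannulation of aryl(alkoxy)carbene complexes of Cr(CO)5 with terminal alkynes, propargylic oxygenated ones included. No stereocentre is formed, and C1' lies outside every bond change, so it should keep its (R) configuration. The selectivity needed is regiochemical and chemoselective: a terminal alkyne places its substituent next to the CO-derived C1 (the opposite orientation would converge on the same naphthazarin anyway), the second ortho position is blocked by OMe, and the β,β-disubstituted enoate and the trisubstituted alkene are too hindered to intercept the carbene, the alkene also standing in a 1,5-relation to the alkyne so that intramolecular cyclopropanation would need a bicyclo[2.1.0]pentane. Moderate temperature and prompt demetalation are chosen so that the benzylic ester does not ionise on the chromium-bound naphthol.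

Step 8
Reactants: 17 (1R)-1-(1-hydroxy-4,5,8-trimethoxynaphthalen-2-yl)-4-methylpent-3-en-1-yl 3-methylbut-2-enoate
Product: 18 (1R)-1-(5,8-dimethoxy-1,4-dioxo-1,4-dihydronaphthalen-2-yl)-4-methylpent-3-en-1-yl 3-methylbut-2-enoate
Conditions: (NH4)2Ce(NO3)6, MeCN/H2O, 0 °C
Reagents that add atoms: water, O
Why: Oxidative demethylation of a para-methoxyphenol by tetravalent cerium should occur on ring B, which the free C1 hydroxyl makes much easier to oxidise than the dimethoxy ring A, with water adding at C4 and methanol leaving, while ester and alkene survive brief treatment at 0 °C.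

Step 9
Reactants: 18 (1R)-1-(5,8-dimethoxy-1,4-dioxo-1,4-dihydronaphthalen-2-yl)-4-methylpent-3-en-1-yl 3-methylbut-2-enoate
Product: 20 (1R)-1-(5,8-dihydroxy-1,4-dioxo-1,4-dihydronaphthalen-2-yl)-4-methylpent-3-en-1-yl 3-methylbut-2-enoate, via diquinone 19 (not isolated)
Conditions: AgO, 6 M HNO3, acetone, rt (short); then CHCl3, aq. Na2S2O4, rt
Reagents that add atoms: water, O
Why: Oxidative demethylation with AgO in nitric acid should take the deactivated dimethoxy ring to the second quinone, and mild dithionite reduction of the tetraketone should give the hydrogen-bonded dihydroxynaphthoquinone, while the ester prevents the C1' oxygen from cyclising onto the alkene and C1' itself is untouched.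

**Compound list**

1 | 2-bromo-1,4-dimethoxybenzene | COc1ccc(OC)c(Br)c1 | starting material
2 | hexacarbonylchromium, Cr(CO)6 | O=C=[Cr](=C=O)(=C=O)(=C=O)(=C=O)=C=O | starting material
3 | 2,5-dimethoxyphenyllithium | [Li]c1cc(OC)ccc1OC | intermediate (not isolated)
4 | lithium pentacarbonyl(2,5-dimethoxybenzoyl)chromate | [Li+].[O-]C(=[Cr](=C=O)(=C=O)(=C=O)(=C=O)=C=O)c1cc(OC)ccc1OC | intermediate (not isolated)
5 | pentacarbonyl[(2,5-dimethoxyphenyl)(methoxy)methylidene]chromium | COC(=[Cr](=C=O)(=C=O)(=C=O)(=C=O)=C=O)c1cc(OC)ccc1OC | intermediate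
6 | 4-methylpent-3-enoic acid | CC(C)=CCC(=O)O | starting material
7 | 1-(1H-imidazol-1-yl)-4-methylpent-3-en-1-one | CC(C)=CCC(=O)n1ccnc1 | intermediate (not isolated)
8 | N-methoxy-N,4-dimethylpent-3-enamide | CC(C)=CCC(=O)N(C)OC | intermediate
9 | ethynyltrimethylsilane | C#C[Si](C)(C)C | starting material
10 | lithium (trimethylsilyl)acetylide | [Li]C#C[Si](C)(C)C | intermediate (not isolated)
11 | 6-methyl-1-(trimethylsilyl)hept-5-en-1-yn-3-one | CC(C)=CCC(=O)C#C[Si](C)(C)C | intermediate
12 | (3R)-6-methyl-1-(trimethylsilyl)hept-5-en-1-yn-3-ol | CC(C)=CC[C@@H](O)C#C[Si](C)(C)C | intermediate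
13 | (3R)-6-methylhept-5-en-1-yn-3-ol | CC(C)=CC[C@@H](O)C#C | intermediate
14 | 3-methylbut-2-enoic acid | CC(C)=CC(=O)O | starting material
15 | (3R)-6-methylhept-5-en-1-yn-3-yl 3-methylbut-2-enoate | CC(C)=CC[C@@H](OC(=O)C=C(C)C)C#C | intermediate
16 | tricarbonyl{η6-(1R)-1-(1-hydroxy-4,5,8-trimethoxynaphthalen-2-yl)-4-methylpent-3-en-1-yl 3-methylbut-2-enoate}chromium | CC(C)=CC[C@@H](OC(=O)C=C(C)C)c1cc(OC)c2c(OC)ccc(OC)c2c1O.O=C=[Cr](=C=O)=C=O | intermediate (not isolated)
17 | (1R)-1-(1-hydroxy-4,5,8-trimethoxynaphthalen-2-yl)-4-methylpent-3-en-1-yl 3-methylbut-2-enoate | CC(C)=CC[C@@H](OC(=O)C=C(C)C)c1cc(OC)c2c(OC)ccc(OC)c2c1O | intermediate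
18 | (1R)-1-(5,8-dimethoxy-1,4-dioxo-1,4-dihydronaphthalen-2-yl)-4-methylpent-3-en-1-yl 3-methylbut-2-enoate | CC(C)=CC[C@@H](OC(=O)C=C(C)C)C1=CC(=O)c2c(OC)ccc(OC)c2C1=O | intermediate
19 | (1R)-4-methyl-1-(1,4,5,8-tetraoxo-1,4,5,8-tetrahydronaphthalen-2-yl)pent-3-en-1-yl 3-methylbut-2-enoate | CC(C)=CC[C@@H](OC(=O)C=C(C)C)C1=CC(=O)C2=C(C1=O)C(=O)C=CC2=O | intermediate (not isolated)
20 | (1R)-1-(5,8-dihydroxy-1,4-dioxo-1,4-dihydronaphthalen-2-yl)-4-methylpent-3-en-1-yl 3-methylbut-2-enoate | CC(C)=CC[C@@H](OC(=O)C=C(C)C)C1=CC(=O)c2c(O)ccc(O)c2C1=O | target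

**Step count and risks**

Total step count: 9. Longest linear sequence: 8 steps (steps 2 to 9, from 4-methylpent-3-enoic acid); the carbene branch is 1 step before convergence.

Steps most likely to fail:

1. Step 7. The C1' acyloxy group may ionise or be eliminated on the electron-rich, chromium-bound naphthol (through an ortho-quinone methide), which would cost both the ester and the configuration; the vinylcarbene may also be diverted to non-phenolic products. The fallback carries the C1' oxygen through the benzannulation as a much poorer leaving group and acylates only after ring B is a quinone. It sets out from alkynol 13 (with complex 5) and returns at quinone 18. Alkynol 13 would be silylated (TBSCl, imidazole, DMF) to tert-butyl(dimethyl){[(3R)-6-methylhept-5-en-1-yn-3-yl]oxy}silane F1. Benzannulation of F1 with 5 under the conditions of step 7 should give 2-[(1R)-1-{[tert-butyl(dimethyl)silyl]oxy}-4-methylpent-3-en-1-yl]-4,5,8-trimethoxynaphthalen-1-ol F2. Oxidation with (NH4)2Ce(NO3)6 in MeCN/H2O should give 2-[(1R)-1-{[tert-butyl(dimethyl)silyl]oxy}-4-methylpent-3-en-1-yl]-5,8-dimethoxynaphthalene-1,4-dione F3. HF·pyridine in THF should free 2-[(1R)-1-hydroxy-4-methylpent-3-en-1-yl]-5,8-dimethoxynaphthalene-1,4-dione F4, and Steglich esterification of F4 with acid 14 (DCC, DMAP) should deliver 18, from which step 9 follows unchanged.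

2. Step 9. The strongly oxidising, strongly acidic second demethylation may over-oxidise or hydrate the side-chain alkene, cleave the ester, or stop short on the deactivated ring. The fallback replaces the redox sequence by a non-oxidative, chelation-directed ether cleavage. It sets out from quinone 18 and returns at target 20. BCl3 in CH2Cl2 at −78 °C should bind each quinone carbonyl together with its peri methoxy oxygen and remove both methyl groups as chloromethane, giving 20 directly after aqueous work-up; no new compound is made.

3. Step 4. The amido-ruthenium catalyst may move the β,γ-double bond into conjugation with the ynone, or facial selectivity may be insufficient for this CH2-flanked ketone. The fallback sets the stereocentre by resolution. It sets out from ynone 11 and returns at alkynol 13. Luche reduction (NaBH4, CeCl3·7H2O, MeOH, −78 °C) should give racemic 6-methyl-1-(trimethylsilyl)hept-5-en-1-yn-3-ol F5, and K2CO3 in MeOH should give racemic 6-methylhept-5-en-1-yn-3-ol F6. Kinetic resolution with Candida antarctica lipase B and vinyl acetate in hexane is expected, by the usual size rule for lipases (small ethynyl against the larger prenyl-methyl group), to acetylate the (3S)-alcohol to (3S)-6-methylhept-5-en-1-yn-3-yl acetate F7. The (3R)-alcohol 13 would then be recovered by chromatography at high conversion, and its configuration would have to be confirmed before use.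

**Further compounds**

F1 | step 7 | tert-butyl(dimethyl){[(3R)-6-methylhept-5-en-1-yn-3-yl]oxy}silane | CC(C)=CC[C@@H](O[Si](C)(C)C(C)(C)C)C#C
F2 | step 7 | 2-[(1R)-1-{[tert-butyl(dimethyl)silyl]oxy}-4-methylpent-3-en-1-yl]-4,5,8-trimethoxynaphthalen-1-ol | CC(C)=CC[C@@H](O[Si](C)(C)C(C)(C)C)c1cc(OC)c2c(OC)ccc(OC)c2c1O
F3 | step 7 | 2-[(1R)-1-{[tert-butyl(dimethyl)silyl]oxy}-4-methylpent-3-en-1-yl]-5,8-dimethoxynaphthalene-1,4-dione | CC(C)=CC[C@@H](O[Si](C)(C)C(C)(C)C)C1=CC(=O)c2c(OC)ccc(OC)c2C1=O
F4 | step 7 | 2-[(1R)-1-hydroxy-4-methylpent-3-en-1-yl]-5,8-dimethoxynaphthalene-1,4-dione | CC(C)=CC[C@@H](O)C1=CC(=O)c2c(OC)ccc(OC)c2C1=O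
F0 | step 9 | none | none
F5 | step 4 | racemic 6-methyl-1-(trimethylsilyl)hept-5-en-1-yn-3-ol | CC(C)=CCC(O)C#C[Si](C)(C)C
F6 | step 4 | racemic 6-methylhept-5-en-1-yn-3-ol | CC(C)=CCC(O)C#C
F7 | step 4 | (3S)-6-methylhept-5-en-1-yn-3-yl acetate | CC(C)=CC[C@H](OC(C)=O)C#C
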